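All runs are simulated with made-up constants, and the scatter is random.

The time allowed comes first: the flask gets 8.0 d, and the ash run, with 1 mM of initiator against the flask's 2.0 mM, read 0% starting material already at 3.00 d, so the flask is allowed longer than ash took to reach that reading, and the charges remain to be counted.

| flask | starting material | reagent | initiator | remark | time |
|---|---|---|---|---|---|
| birch | 0.20 M | 0.13 M | 2 mM | run made earlier |  |
| larch | 0.20 M | 0.52 M | 2 mM | run made earlier |  |
| ash | 0.20 M | 0.26 M | 1 mM | run made earlier |  |
| flask | 0.20 M | 0.260 M | 2.0 mM |  | 8.0 d |

- birch (time / d: starting material / %, target / %, isomer of the product / %): 0.625: 36, 30, 32; 1.25: 34, 34, 31; 2.50: 34, 30, 35; 4.00: 36, 32, 30; 8.00: 34, 33, 34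
- larch (time / d: starting material / %, target / %, isomer of the product / %): 0.625: 0, 51, 50; 2.08: 0, 51, 51; 4.00: 0, 50, 48; 6.00: 1, 52, 51; 8.00: 0, 49, 51
- ash (time / d: starting material / %, target / %, isomer of the product / %): 1.67: 4, 50, 49; 3.00: 0, 53, 51; 5.00: 1, 50, 51; 6.00: 1, 53, 50; 8.00: 0, 53, 49

(scatter of a reading: 1.5 percentage points)

- a species is counted by the starting material in it: one ended chains A counts as two
- candidate steps: initiator -> 2 initiating radical; 2 second chain carrier -> ended chains B; reagent + first chain carrier -> target + second chain carrier; starting material + second chain carrier -> released group + first chain carrier; target <-> isomer of the product; starting material + initiating radical -> capped initiator + first chain carrier; 2 first chain carrier -> ended chains A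
- the reaction counts as stopped when no species that holds the starting material changes by six tenths of a point or more over the second half of the time

- which holds at 8.0 d: what has brought the reaction to rest, or that it has not come to rest (forward and back rates have come level / all of the starting material has reacted / the reagent has run out first / it is still moving)
- conversion of starting material at 8.0 d
- amount of target at 8.0 d, in percent of the starting material charged
- amount of isomer of the product at 8.0 d, in percent of the starting material charged

1. The bench rule is to count equivalents, freezing one reagent used per starting material converted. The birch run supports this: its reagent over its starting material is 0.650, and at 8.00 d it reads 67.0% of target and isomer together, with 34% starting material standing beside them.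

2. For the flask, the same ratio is 1.30; this is the reagent cover, the fraction of the starting-material charge that the reagent can carry through.

3. The rule has its border at a cover of 1. Below it, in birch, the reagent is the limiting reagent and the cover gives the products; above it, in ash at 1.30 and larch at 2.60, the ceiling is the charge of starting material itself, and both runs read about 0% of it at 8.00 d.

4. Target and isomer read level from the earliest readings, 51% and 50% in larch at 0.625 d, so this reckoning freezes a level split: conversion 100%, each product 50.0%.

5. The forecast says all of the starting material has reacted, conversion 100%, target 50.2%, isomer 49.8%, reasoning from ash that “so it should finish sooner”.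

6. The flask gives all of the starting material has reacted, conversion 100%, target 50.7%, isomer 49.2%.

    initiator → 2 initiating radical (k = 0.0120 /h)
    2 second chain carrier → ended chains B (k = 6.90 × 10⁶ /M/s)
    reagent + first chain carrier → target + second chain carrier (k = 19000 /M/s)
    starting material + second chain carrier → released group + first chain carrier (k = 17000 /M/s)
    target ⇌ isomer of the product (K = 0.970, k = 0.230 /h)
    starting material + initiating radical → capped initiator + first chain carrier (k = 3.00 × 10⁵ /M/s)
    2 first chain carrier → ended chains A (k = 1.50 × 10⁸ /M/s)

Because of the way back from isomer to target, the flask holds 50.7% target, while the run without that way back holds 0%. Reckoned from the cover, 23.1% of the reagent's own charge stays unused in the flask, which holds 23% of it at 8.00 d.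

In the neighbour flask with 0.50 M starting material, the cover is 0.520, below the border, which gives 26.0% of each product. That neighbour computes to 26.4% target and 25.6% isomer, with 47.3% starting material remaining.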